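## Structural features

The target is a C40 carotenoid diester in which two trimethylated six-membered end rings are joined through C6 and C6' by an all-E nonaene chain (C7 to C7') carrying methyl groups at C9, C13, C13' and C9', and O3 and O3' each bear a hexadecanoyl group. Ring A is a cyclohexane fused across C5–C6 to an oxirane (a 7-oxabicyclo[4.1.0]heptane), so that C5 and C6 are adjacent, fully substituted stereocentres (5R,6S), and the ester oxygen at C3 (3S) lies on the ring face opposite the oxirane oxygen. The other end is an ε ring, a cyclohex-4'-ene in which C3' (allylic ester, 3'R) and C6' (doubly allylic methine, 6'R) are 1,4-related and trans. Fragile are the oxirane (allylic to C7=C8 and turned by acid into the 5,8-furanoid ether), the allylic C3' ester together with the C6' hydrogen (whose loss erases that stereocentre), the two esters (which exclude hydride and alkoxide reagents once present) and the polyene itself (light, oxygen, acid, E/Z drift). The real difficulty is the anti relation between O3 and the oxirane on a tetrasubstituted C5=C6 alkene, where steric bias is small, together with an acid-free, ester-tolerant union of two different end groups. The key step exploits the homoallylic position of C3 relative to C5=C6 inside ring A: a C3 hydroxyl bound to vanadium can pass oxygen to that alkene only on its own face, and a later SN2 inversion at C3 by the carboxylate turns the syn relation into the anti one.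

## Logic of the disconnections

31 is cut at C11=C12 into 16 (C11 as formyl carbon) and 29 (C12 as phosphonate α-carbon, reacting as the carbanion 30). Cutting here keeps the whole acid-sensitive oxirane end as an electrophile, so it never has to pass through a phosphonium salt made with HBr. The gain is two fragments of similar size, each already carrying its stereocentres and its ester. The forward step must be an E-selective olefination that is cold, aprotic and free of acid and alkoxide.

29 is cut at C11'=C12' into 23 and 27 (the latter reacting as 28). Because 27 is symmetric, either end can react, and the ten central carbons arrive in one piece with three E alkenes already set. The demand is that only one phosphonate of 27 reacts, and that the base does not cause vinylogous loss of carboxylate from 23.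

27 is cut at its two C–P bonds back to 24 (through 26 and 25). 24 is a catalogue dialdehyde with the correct geometry, so the gain is that no alkene of the centre has to be made. The demand is substitution at the allylic termini without scrambling of the triene.

16 is cut at the C3–O bond into 14 and 15, with inversion at C3. A hydroxyl-directed epoxidation can only give the syn isomer, so forming the ester by displacement both installs the acyl group and corrects the relative configuration. This cut is placed after the i-Bu2AlH reduction, because an ester introduced at the ketone stage would not survive that step. The demand is a clean SN2 at a secondary ring carbinol without elimination.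

14 is cut at C9=C10 into 10 and 11 (through 13 and the carbanion 12). An N-methoxy-N-methylamide reaches the aldehyde level in one reduction with a neutral work-up, so no acidic hydrolysis and no separate alcohol oxidation is needed. The demand is E geometry in the olefination of a methyl ketone.

10 is cut at the C5–O and C6–O bonds to 9. This is the strategic cut: the oxirane and two stereocentres come from one oxygen-atom transfer directed by the C3 hydroxyl. The demand is delivery to C5=C6 only, on the hydroxyl face only.

9 is cut at C6–C7 into 6 and 7 (through 8). Joining an enol triflate to a vinyl ketone gives the E dienone directly. It replaces a sequence of carbonyl addition, alkyne reduction, dehydration of a tertiary allylic alcohol (which can transpose) and alcohol oxidation. The demand is a Heck coupling at a tetrasubstituted triflate.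

6 is traced to 1 through 5, 4, 3 and 2. The ring of 1 contains every ring carbon. Only the carbinol centre has to be pure, because the methyl-bearing centre of 3 is erased on enolisation. Hydride reagents favour the other carbinol epimer (the axial methyl at C2 blocks the required approach), so the demand is an enzyme that gives the 4S alcohol, and no racemisation of 2 before it is reduced.

23 is cut at the acyl–O3' bond into 22 and 15. This is a plain acylation with retention, placed after the last hydride step of that branch.

22 is traced to 17 and 11 through 21, 20 and 19, with 18 as the olefinating carbanion (C9'=C10' and the C3'–O bond). 17 supplies the ε ring and C6'. The C3' oxygen comes from allylic oxidation followed by face-selective reduction. The amide route avoids an allylic alcohol oxidation that could not tell the chain carbinol from the ring carbinol. The demands are an olefination in which no free base meets the ketone, a base-free oxidation (C6' becomes vinylogously acidic) and a trans-selective reduction.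

## Other disconnections considered

Alternative 1: The cut is the C1'–C6' bond of the ε ring. In the forward step SnCl4 ionises the tertiary carbinol of the open-chain allylsilane A2; C6' of the (Z)-allylsilane captures the C1' cation and the silyl group leaves, giving the methylidenecyclohexane A1.
- In favour: a chair transition state with the silyloxy and acyloxymethyl groups equatorial sets the trans C3'/C6' relation from a single acyclic carbinol centre. No enantiopure 17, no CrO3 oxidation and no face-selective ketone reduction are needed. On the stereochemistry of the ε ring this is the better plan.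
- Against: A1 carries an exocyclic alkene, which must be moved to C4'=C5' without going on to C5'=C6' (that would erase C6'). C7' must then be built from the acyloxymethyl group by deprotection, oxidation and two olefinations. A2 itself needs several steps.
- Comparison: structurally it solves only the ε end, and the oxirane end would still need the chosen key step, so the two are complementary. Mechanistically it is a cationic closure with Lewis acid, whereas the chosen ε branch uses neutral or hydride steps on a purchased ring. In step count the chosen branch (five steps from 17) should be clearly shorter.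

Alternative 2: The cuts are C13'–CH3 and C14'–C15'. AlMe3 with catalytic Cp2ZrCl2 adds methyl and aluminium syn across the terminal alkyne of A4. A4 is strictly a trienyne, since C7'=C8', C9'=C10' and C11'=C12' are already present beside the C13'≡C14' triple bond. The alkenylalane is passed to zinc (ZnCl2) and coupled by Pd(PPh3)4 with A5 at its carbon–iodine bond, giving the bromide A3.
- In favour: the trisubstituted C13'=C14' alkene is set by syn carbometalation, which is a better source of E geometry than olefination of a methyl ketone. A3 is ready for a second neutral cross-coupling under Pd(PPh3)4 that an allylic oxirane should tolerate. In convergence it is the equal of the chosen plan.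
- Against: AlMe3 excludes an ester on that fragment, so O3' must travel as a silyl ether and be exchanged for the palmitate on a long polyene (two extra steps). The oxirane end would have to become a C20 alkenyl metal, which is longer to build than 16. The step itself does nothing for the C3/C5/C6 problem.
- Comparison: better on alkene geometry, equal on convergence, worse on ester compatibility and step count.

Alternative 3: The cuts are C5–C6 and C6–O. KOtBu deprotonates the α-chloro ester of the open-chain keto ester A7. The enolate adds to the C5 methyl ketone to close ring A, and the C5 alkoxide displaces chloride to close the oxirane, giving the glycidic ester A6.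
- In favour: C3 already has the target configuration, so no inversion is needed; on that point it is better than the chosen plan. Ring and oxirane form in one operation, and the ester at C6 is a handle for C7.
- Against: C5 and C6 are controlled only by a 1,3-relation to C3 in a reversible aldol between a neopentyl-type enolate and a methyl ketone. Retro-aldol, ketone enolisation and the need for an anti alkoxide/chloride arrangement all weigh on it. A7 must be made enantiopure, and A6 still needs reduction, oxidation and olefination to reach the stage of 10.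
- Comparison: structurally it builds what the chosen plan buys (the ring of 1). Mechanistically its stereocontrol rests on conformational preference, whereas the chosen step fixes the face through a covalent vanadium–oxygen bond. It saves the inversion but costs more steps overall.

Key step: step 7

Assumption: 17 is bought as the (R) enantiomer, and 11 and 24 are catalogue compounds.

Remark: the descriptor of C3 changes from S in 9 to R in 10 although no bond at C3 is touched (the oxirane oxygen raises C4 above C2 in priority); the inversion in step 10 then gives 3S.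

## Route

Step 1
Reactants: 1 ketoisophorone (2,6,6-trimethylcyclohex-2-ene-1,4-dione)
Product: 2 (6R)-2,2,6-trimethylcyclohexane-1,4-dione ((6R)-levodione)
Conditions: ene-reductase (old yellow enzyme 2), NADP+ (cat.), glucose dehydrogenase, D-glucose, phosphate buffer pH 6.5, 30 °C
Reagents that add atoms: none
Why: Enzymatic asymmetric reduction of the enedione C=C bond (flavin-dependent ene-reductase, for which this substrate is a standard case); the active site fixes the face of hydrogen delivery at the methyl-bearing carbon and gives 6R, and slightly acidic buffer with prompt extraction limits enolisation of the new α-centre.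

Step 2
Reactants: 2 (6R)-2,2,6-trimethylcyclohexane-1,4-dione
Product: 3 (4S,6R)-4-hydroxy-2,2,6-trimethylcyclohexan-1-one
Conditions: (4S)-selective NADPH-dependent ketoreductase, NADP+ (cat.), glucose dehydrogenase, D-glucose, phosphate buffer pH 6.5, 30 °C
Reagents that add atoms: none
Why: Enzymatic carbonyl reduction at C4 only (C1 is flanked by a quaternary and a tertiary carbon); a Prelog-selective ketoreductase that places the gem-dimethyl side in its large pocket should set 4S, the cis diequatorial alcohol that hydride reagents do not give cleanly. C6 is a spectator that is erased in step 4.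

Step 3
Reactants: 3 (4S,6R)-4-hydroxy-2,2,6-trimethylcyclohexan-1-one
Product: 4 (4S,6R)-4-(tert-butyldimethylsilyloxy)-2,2,6-trimethylcyclohexan-1-one
Conditions: TBSCl, imidazole, DMF, 25 °C
Reagents that add atoms: tert-butyldimethylsilyl chloride, CC(C)(C)[Si](C)(C)Cl
Why: Silylation of a secondary alcohol; the silyl ether masks the hydroxyl during enolate and Heck chemistry and leaves C4 untouched.

Step 4
Reactants: 4 (4S,6R)-4-(tert-butyldimethylsilyloxy)-2,2,6-trimethylcyclohexan-1-one
Product: 6 (4S)-4-(tert-butyldimethylsilyloxy)-2,6,6-trimethylcyclohex-1-en-1-yl trifluoromethanesulfonate, via lithium enolate 5 (not isolated)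
Conditions: LiN(i-Pr)2, THF, −78 → 0 °C; PhNTf2, 0 → 25 °C
Reagents that add atoms: N-phenylbis(trifluoromethanesulfonimide), O=S(=O)(N(c1ccccc1)S(=O)(=O)C(F)(F)F)C(F)(F)F
Why: Enolate O-sulfonylation; the ketone has one α-hydrogen only (the other α-carbon is quaternary), so a single enolate and a single tetrasubstituted enol triflate form. The methyl-bearing stereocentre is erased on purpose, and the silyloxy group is γ to the enolate carbon and cannot be eliminated.

Step 5
Reactants: 6 (4S)-4-(tert-butyldimethylsilyloxy)-2,6,6-trimethylcyclohex-1-en-1-yl trifluoromethanesulfonate; 7 methyl vinyl ketone (but-3-en-2-one)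
Product: 8 (E)-4-[(4S)-4-(tert-butyldimethylsilyloxy)-2,6,6-trimethylcyclohex-1-en-1-yl]but-3-en-2-one ((3S)-3-silyloxy-β-ionone)
Conditions: Pd(OAc)2 (5 mol %), PPh3 (10 mol %), Et3N, DMF, 70 °C
Reagents that add atoms: none
Why: Mizoroki–Heck reaction of an alkenyl triflate with an enone; zerovalent palladium formed in the flask inserts into the C–O bond of the triflate, the alkenylpalladium adds across the vinyl ketone and syn β-hydride elimination gives the E dienone. The new C6–C7 bond carries no stereocentre.

Step 6
Reactants: 8 (E)-4-[(4S)-4-(tert-butyldimethylsilyloxy)-2,6,6-trimethylcyclohex-1-en-1-yl]but-3-en-2-one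
Product: 9 (3S)-3-hydroxy-β-ionone ((E)-4-[(4S)-4-hydroxy-2,6,6-trimethylcyclohex-1-en-1-yl]but-3-en-2-one)
Conditions: Bu4NF, THF, 0 → 25 °C
Reagents that add atoms: none
Why: Fluoride cleavage of the silyl ether; it frees the homoallylic hydroxyl needed for direction and does not touch the dienone.

Step 7
Reactants: 9 (3S)-3-hydroxy-β-ionone
Product: 10 (3R,5R,6S)-5,6-epoxy-3-hydroxy-5,6-dihydro-β-ionone ((E)-4-[(1S,2R,4R)-4-hydroxy-2,6,6-trimethyl-7-oxabicyclo[4.1.0]heptan-1-yl]but-3-en-2-one; oxirane syn to the hydroxyl)
Conditions: VO(acac)2 (5 mol %), t-BuOOH (anhydrous, in decane, 2 equiv), toluene, 25 → 40 °C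
Reagents that add atoms: tert-butyl hydroperoxide, CC(C)(C)OO
Why: Hydroxyl-directed epoxidation of a cyclic homoallylic alcohol by a vanadium alkylperoxide, the closest known type being the vanadium-catalysed epoxidation of cyclohex-3-en-1-ols. The hydroperoxide oxidises VO(acac)2 to a pentavalent vanadium species that binds O3 as an alkoxide and tert-butylperoxide in an η2 mode. In the half-chair with the C3–O bond pseudoaxial the bound peroxide oxygen sits over C5=C6 and is transferred in one concerted step, so the oxirane closes by a suprafacial [2+1] oxygen-atom transfer in which both C–O bonds form together on the hydroxyl face. C5 and C6 are set at once: their mutual relation follows from the cis ring alkene and their absolute sense from the C3 stereocentre through the vanadium–oxygen bond, which should give the 5R,6S oxirane syn to O3. Site selectivity against C7=C8 is secured because that alkene is polarised by the ketone and out of reach of the tether, whereas C5=C6 is tetrasubstituted, twisted out of conjugation and two atoms from the carbinol. Oxidation of the carbinol to a ketone should not compete, because transfer to the tethered alkene is intramolecular. The medium is neutral and the only by-product is tert-butanol, so the allylic oxirane has no reason to rearrange.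

Step 8
Reactants: 10 (3R,5R,6S)-5,6-epoxy-3-hydroxy-5,6-dihydro-β-ionone; 11 diethyl [2-(methoxy(methyl)amino)-2-oxoethyl]phosphonate
Product: 13 (2E,4E)-5-[(1S,2R,4R)-4-hydroxy-2,6,6-trimethyl-7-oxabicyclo[4.1.0]heptan-1-yl]-N-methoxy-N,3-dimethylpenta-2,4-dienamide, via sodium phosphonate carbanion 12 (not isolated)
Conditions: NaH (2.4 equiv), 11 (2.5 equiv), THF, 0 °C; then 10, 0 → 40 °C
Reagents that add atoms: none
Why: Horner–Wadsworth–Emmons olefination of a methyl ketone; the preformed stabilised carbanion is too weak a base to deprotonate the carbinol, and equilibration before elimination should favour the 9E amide, the minor 9Z isomer being removed by chromatography. The C3 hydroxyl lies on the same face as the oxirane oxygen, so it cannot attack C5 from the rear and the oxirane should stay closed.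

Step 9
Reactants: 13 (2E,4E)-5-[(1S,2R,4R)-4-hydroxy-2,6,6-trimethyl-7-oxabicyclo[4.1.0]heptan-1-yl]-N-methoxy-N,3-dimethylpenta-2,4-dienamide
Product: 14 (2E,4E)-5-[(1S,2R,4R)-4-hydroxy-2,6,6-trimethyl-7-oxabicyclo[4.1.0]heptan-1-yl]-3-methylpenta-2,4-dienal
Conditions: i-Bu2AlH (3 equiv), THF, −78 °C; aq. KNaC4H4O6 work-up
Reagents that add atoms: none
Why: Reduction of an N-methoxy-N-methylamide stops at the aldehyde because the chelated aluminium hemiaminal persists until work-up; the tetrasubstituted oxirane is not opened at −78 °C and the tartrate work-up is neutral. This is the last hydride step of the branch, and it is placed before the ester is introduced.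

Step 10
Reactants: 14 (2E,4E)-5-[(1S,2R,4R)-4-hydroxy-2,6,6-trimethyl-7-oxabicyclo[4.1.0]heptan-1-yl]-3-methylpenta-2,4-dienal; 15 palmitic acid (hexadecanoic acid)
Product: 16 (2E,4E)-5-[(1S,2R,4S)-4-(hexadecanoyloxy)-2,6,6-trimethyl-7-oxabicyclo[4.1.0]heptan-1-yl]-3-methylpenta-2,4-dienal (carotenoid numbering 3S,5R,6S; ester anti to the oxirane)
Conditions: PPh3, DIAD, THF, 0 → 25 °C
Reagents that add atoms: none
Why: Mitsunobu esterification; O3 is activated as an oxyphosphonium ion and the carboxylate displaces it by SN2, so C3 is inverted and the ester oxygen ends anti to the oxirane. The enal and the oxirane are inert to the phosphine–azodicarboxylate betaine.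

Step 11
Reactants: 17 (R)-α-ionone ((E)-4-[(1R)-2,6,6-trimethylcyclohex-2-en-1-yl]but-3-en-2-one); 11 diethyl [2-(methoxy(methyl)amino)-2-oxoethyl]phosphonate
Product: 19 (2E,4E)-N-methoxy-N,3-dimethyl-5-[(1R)-2,6,6-trimethylcyclohex-2-en-1-yl]penta-2,4-dienamide, via potassium phosphonate carbanion 18 (not isolated)
Conditions: 11 (1.6 equiv), KN(SiMe3)2 (1.5 equiv), THF, −78 → 0 °C; then 17, 0 → 25 °C
Reagents that add atoms: none
Why: Horner–Wadsworth–Emmons olefination of a methyl ketone with the potassium salt of the phosphonate, made with a soluble amide base kept below the amount of 11 so that no free base meets the ketone. The stabilised carbanion should add to the unhindered carbonyl faster than it can remove the hindered, vinylogously acidic C6' hydrogen, so the 6'R centre should be kept, and the 9'E isomer should predominate.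

Step 12
Reactants: 19 (2E,4E)-N-methoxy-N,3-dimethyl-5-[(1R)-2,6,6-trimethylcyclohex-2-en-1-yl]penta-2,4-dienamide
Product: 20 (2E,4E)-N-methoxy-N,3-dimethyl-5-[(1R)-2,6,6-trimethyl-4-oxocyclohex-2-en-1-yl]penta-2,4-dienamide
Conditions: CrO3, 3,5-dimethylpyrazole, CH2Cl2, −20 °C
Reagents that add atoms: chromium trioxide, O=[Cr](=O)=O
Why: Allylic oxidation of a ring methylene to the enone by the complex of hexavalent chromium with 3,5-dimethylpyrazole; C3' is the only secondary allylic position, as in the known oxidation of α-ionone derivatives at that carbon. The base-free medium avoids deprotonation at C6', which becomes vinylogously acidic once the ketone is present.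

Step 13
Reactants: 20 (2E,4E)-N-methoxy-N,3-dimethyl-5-[(1R)-2,6,6-trimethyl-4-oxocyclohex-2-en-1-yl]penta-2,4-dienamide
Product: 21 (2E,4E)-5-[(1R,4R)-4-hydroxy-2,6,6-trimethylcyclohex-2-en-1-yl]-N-methoxy-N,3-dimethylpenta-2,4-dienamide
Conditions: LiBH(s-Bu)3, THF, −78 °C
Reagents that add atoms: none
Why: 1,2-Reduction of a β,β-disubstituted cyclohexenone by a bulky trialkylborohydride; the hydride should approach anti to the axial C1' methyl (1,3-diaxial shielding), that is on the face of the pseudoaxial side chain. The new hydroxyl is thereby placed trans to the side chain at C6' (3'R). The conjugated amide should not react at this temperature.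

Step 14
Reactants: 21 (2E,4E)-5-[(1R,4R)-4-hydroxy-2,6,6-trimethylcyclohex-2-en-1-yl]-N-methoxy-N,3-dimethylpenta-2,4-dienamide
Product: 22 (2E,4E)-5-[(1R,4R)-4-hydroxy-2,6,6-trimethylcyclohex-2-en-1-yl]-3-methylpenta-2,4-dienal
Conditions: i-Bu2AlH (2.5 equiv), THF, −78 °C; aq. KNaC4H4O6 work-up
Reagents that add atoms: none
Why: Amide-to-aldehyde reduction as in step 9; it gives the aldehyde without an alcohol oxidation, which could not distinguish the chain carbinol from the allylic ring carbinol, and the neutral work-up spares the ionisable C3' alcohol.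

Step 15
Reactants: 22 (2E,4E)-5-[(1R,4R)-4-hydroxy-2,6,6-trimethylcyclohex-2-en-1-yl]-3-methylpenta-2,4-dienal; 15 palmitic acid
Product: 23 (1R,4R)-3,5,5-trimethyl-4-[(1E,3E)-3-methyl-5-oxopenta-1,3-dien-1-yl]cyclohex-2-en-1-yl hexadecanoate
Conditions: DCC, DMAP (cat.), CH2Cl2, 0 → 25 °C
Reagents that add atoms: none
Why: Steglich esterification (carbodiimide activation and acyl transfer through the acylpyridinium ion); the C3'–O bond is not broken, so 3'R is retained.

Step 16
Reactants: 24 (2E,4E,6E)-2,7-dimethylocta-2,4,6-trienedial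
Product: 25 (2E,4E,6E)-2,7-dimethylocta-2,4,6-triene-1,8-diol
Conditions: NaBH4, MeOH–THF, 0 °C
Reagents that add atoms: none
Why: 1,2-Hydride reduction of both enal carbonyls; the triene geometry is not affected.

Step 17
Reactants: 25 (2E,4E,6E)-2,7-dimethylocta-2,4,6-triene-1,8-diol
Product: 26 (2E,4E,6E)-1,8-dibromo-2,7-dimethylocta-2,4,6-triene
Conditions: PBr3, pyridine (cat.), Et2O, −10 °C, dark
Reagents that add atoms: phosphorus tribromide, BrP(Br)Br
Why: Conversion of primary allylic alcohols into bromides through their phosphite esters; low temperature and exclusion of light should keep the triene intact.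

Step 18
Reactants: 26 (2E,4E,6E)-1,8-dibromo-2,7-dimethylocta-2,4,6-triene
Product: 27 tetraethyl [(2E,4E,6E)-2,7-dimethylocta-2,4,6-triene-1,8-diyl]bis(phosphonate)
Conditions: P(OEt)3, toluene, 110 °C
Reagents that add atoms: triethyl phosphite, CCOP(OCC)OCC
Why: Michaelis–Arbuzov reaction of primary allylic bromides at both termini.

Step 19
Reactants: 27 tetraethyl [(2E,4E,6E)-2,7-dimethylocta-2,4,6-triene-1,8-diyl]bis(phosphonate) (3 equiv); 23 (1R,4R)-3,5,5-trimethyl-4-[(1E,3E)-3-methyl-5-oxopenta-1,3-dien-1-yl]cyclohex-2-en-1-yl hexadecanoate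
Product: 29 diethyl [(2E,4E,6E,8E,10E,12E)-13-[(1R,4R)-4-(hexadecanoyloxy)-2,6,6-trimethylcyclohex-2-en-1-yl]-2,7,11-trimethyltrideca-2,4,6,8,10,12-hexaen-1-yl]phosphonate, via sodium phosphonate carbanion 28 (not isolated)
Conditions: NaN(SiMe3)2 (1 equiv), THF, −78 °C; then 23, −78 → 0 °C, dark
Reagents that add atoms: none
Why: Horner–Wadsworth–Emmons olefination of an enal with an allylic phosphonate carbanion, which should form C11'=C12' with E geometry. The bisphosphonate is in excess and only one equivalent of a non-nucleophilic amide base is used, so one end should react while the other phosphonate stays for step 20; the unused 27 is recovered.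

Step 20
Reactants: 29 diethyl [(2E,4E,6E,8E,10E,12E)-13-[(1R,4R)-4-(hexadecanoyloxy)-2,6,6-trimethylcyclohex-2-en-1-yl]-2,7,11-trimethyltrideca-2,4,6,8,10,12-hexaen-1-yl]phosphonate; 16 (2E,4E)-5-[(1S,2R,4S)-4-(hexadecanoyloxy)-2,6,6-trimethyl-7-oxabicyclo[4.1.0]heptan-1-yl]-3-methylpenta-2,4-dienal
Product: 31 (3S,5R,6S,3'R,6'R)-5,6-epoxy-5,6-dihydro-β,ε-carotene-3,3'-diyl dihexadecanoate (CNP0344034.1), via sodium phosphonate carbanion 30 (not isolated)
Conditions: NaN(SiMe3)2 (1.05 equiv), THF, −78 °C; then 16, −78 → 0 °C, argon, dark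
Reagents that add atoms: none
Why: Second Horner–Wadsworth–Emmons olefination; the C12 carbanion adds to the C11 aldehyde and elimination should give C11=C12 with E geometry. The conditions are aprotic, cold and free of acid and alkoxide, so both esters, the allylic oxirane and C6'–H should survive, and no stereocentre is touched; the all-E isomer is expected to be the one that crystallises.

## Compound list

1 | ketoisophorone (2,6,6-trimethylcyclohex-2-ene-1,4-dione) | CC1=CC(=O)CC(C)(C)C1=O | starting material
2 | (6R)-2,2,6-trimethylcyclohexane-1,4-dione | O=C1CC(C)(C)C(=O)[C@H](C)C1 | intermediate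
3 | (4S,6R)-4-hydroxy-2,2,6-trimethylcyclohexan-1-one | O[C@@H]1CC(C)(C)C(=O)[C@H](C)C1 | intermediate
4 | (4S,6R)-4-(tert-butyldimethylsilyloxy)-2,2,6-trimethylcyclohexan-1-one | CC(C)(C)[Si](C)(C)O[C@@H]1CC(C)(C)C(=O)[C@H](C)C1 | intermediate
5 | lithium (4S)-4-(tert-butyldimethylsilyloxy)-2,6,6-trimethylcyclohex-1-en-1-olate (not isolated) | [Li+].CC(C)(C)[Si](C)(C)O[C@@H]1CC(C)(C)C([O-])=C(C)C1 | intermediate
6 | (4S)-4-(tert-butyldimethylsilyloxy)-2,6,6-trimethylcyclohex-1-en-1-yl trifluoromethanesulfonate | CC(C)(C)[Si](C)(C)O[C@@H]1CC(C)(C)C(OS(=O)(=O)C(F)(F)F)=C(C)C1 | intermediate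
7 | methyl vinyl ketone (but-3-en-2-one) | C=CC(C)=O | starting material
8 | (E)-4-[(4S)-4-(tert-butyldimethylsilyloxy)-2,6,6-trimethylcyclohex-1-en-1-yl]but-3-en-2-one | CC(C)(C)[Si](C)(C)O[C@@H]1CC(C)(C)C(/C=C/C(C)=O)=C(C)C1 | intermediate
9 | (3S)-3-hydroxy-β-ionone | O[C@@H]1CC(C)(C)C(/C=C/C(C)=O)=C(C)C1 | intermediate
10 | (3R,5R,6S)-5,6-epoxy-3-hydroxy-5,6-dihydro-β-ionone (oxirane syn to hydroxyl) | O[C@@H]1CC(C)(C)[C@]2(/C=C/C(C)=O)O[C@]2(C)C1 | intermediate
11 | diethyl [2-(methoxy(methyl)amino)-2-oxoethyl]phosphonate | CCOP(=O)(CC(=O)N(C)OC)OCC | starting material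
12 | sodium salt of 11, phosphonate carbanion (not isolated) | [Na+].CCOP(=O)(OCC)[CH-]C(=O)N(C)OC | intermediate
13 | (2E,4E)-5-[(1S,2R,4R)-4-hydroxy-2,6,6-trimethyl-7-oxabicyclo[4.1.0]heptan-1-yl]-N-methoxy-N,3-dimethylpenta-2,4-dienamide | O[C@@H]1CC(C)(C)[C@]2(/C=C/C(C)=C/C(=O)N(C)OC)O[C@]2(C)C1 | intermediate
14 | (2E,4E)-5-[(1S,2R,4R)-4-hydroxy-2,6,6-trimethyl-7-oxabicyclo[4.1.0]heptan-1-yl]-3-methylpenta-2,4-dienal | O[C@@H]1CC(C)(C)[C@]2(/C=C/C(C)=C/C=O)O[C@]2(C)C1 | intermediate
15 | palmitic acid (hexadecanoic acid) | CCCCCCCCCCCCCCCC(=O)O | starting material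
16 | (2E,4E)-5-[(1S,2R,4S)-4-(hexadecanoyloxy)-2,6,6-trimethyl-7-oxabicyclo[4.1.0]heptan-1-yl]-3-methylpenta-2,4-dienal | CCCCCCCCCCCCCCCC(=O)O[C@H]1CC(C)(C)[C@]2(/C=C/C(C)=C/C=O)O[C@]2(C)C1 | intermediate
17 | (R)-α-ionone | CC(=O)/C=C/[C@H]1C(C)=CCCC1(C)C | starting material
18 | potassium salt of 11, phosphonate carbanion (not isolated) | [K+].CCOP(=O)(OCC)[CH-]C(=O)N(C)OC | intermediate
19 | (2E,4E)-N-methoxy-N,3-dimethyl-5-[(1R)-2,6,6-trimethylcyclohex-2-en-1-yl]penta-2,4-dienamide | CON(C)C(=O)/C=C(C)/C=C/[C@H]1C(C)=CCCC1(C)C | intermediate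
20 | (2E,4E)-N-methoxy-N,3-dimethyl-5-[(1R)-2,6,6-trimethyl-4-oxocyclohex-2-en-1-yl]penta-2,4-dienamide | CON(C)C(=O)/C=C(C)/C=C/[C@H]1C(C)=CC(=O)CC1(C)C | intermediate
21 | (2E,4E)-5-[(1R,4R)-4-hydroxy-2,6,6-trimethylcyclohex-2-en-1-yl]-N-methoxy-N,3-dimethylpenta-2,4-dienamide | CON(C)C(=O)/C=C(C)/C=C/[C@H]1C(C)=C[C@H](O)CC1(C)C | intermediate
22 | (2E,4E)-5-[(1R,4R)-4-hydroxy-2,6,6-trimethylcyclohex-2-en-1-yl]-3-methylpenta-2,4-dienal | O=C/C=C(C)/C=C/[C@H]1C(C)=C[C@H](O)CC1(C)C | intermediate
23 | (1R,4R)-3,5,5-trimethyl-4-[(1E,3E)-3-methyl-5-oxopenta-1,3-dien-1-yl]cyclohex-2-en-1-yl hexadecanoate | O=C/C=C(C)/C=C/[C@H]1C(C)=C[C@H](OC(=O)CCCCCCCCCCCCCCC)CC1(C)C | intermediate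
24 | (2E,4E,6E)-2,7-dimethylocta-2,4,6-trienedial | O=C/C(C)=C/C=C/C=C(C)/C=O | starting material
25 | (2E,4E,6E)-2,7-dimethylocta-2,4,6-triene-1,8-diol | OC/C(C)=C/C=C/C=C(C)/CO | intermediate
26 | (2E,4E,6E)-1,8-dibromo-2,7-dimethylocta-2,4,6-triene | BrC/C(C)=C/C=C/C=C(C)/CBr | intermediate
27 | tetraethyl [(2E,4E,6E)-2,7-dimethylocta-2,4,6-triene-1,8-diyl]bis(phosphonate) | CCOP(=O)(OCC)C/C(C)=C/C=C/C=C(C)/CP(=O)(OCC)OCC | intermediate
28 | monosodium salt of 27, phosphonate carbanion (not isolated) | [Na+].CCOP(=O)(OCC)[CH-]/C(C)=C/C=C/C=C(C)/CP(=O)(OCC)OCC | intermediate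
29 | diethyl [(2E,4E,6E,8E,10E,12E)-13-[(1R,4R)-4-(hexadecanoyloxy)-2,6,6-trimethylcyclohex-2-en-1-yl]-2,7,11-trimethyltrideca-2,4,6,8,10,12-hexaen-1-yl]phosphonate | CCOP(=O)(OCC)C/C(C)=C/C=C/C=C(C)/C=C/C=C(C)/C=C/[C@H]1C(C)=C[C@H](OC(=O)CCCCCCCCCCCCCCC)CC1(C)C | intermediate
30 | sodium salt of 29, phosphonate carbanion (not isolated) | [Na+].CCOP(=O)(OCC)[CH-]/C(C)=C/C=C/C=C(C)/C=C/C=C(C)/C=C/[C@H]1C(C)=C[C@H](OC(=O)CCCCCCCCCCCCCCC)CC1(C)C | intermediate
31 | (3S,5R,6S,3'R,6'R)-5,6-epoxy-5,6-dihydro-β,ε-carotene-3,3'-diyl dihexadecanoate | CCCCCCCCCCCCCCCC(=O)O[C@H]1CC(C)(C)[C@]2(/C=C/C(C)=C/C=C/C(C)=C/C=C/C=C(C)/C=C/C=C(C)/C=C/[C@H]3C(C)=C[C@H](OC(=O)CCCCCCCCCCCCCCC)CC3(C)C)O[C@]2(C)C1 | target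

## Step count and risk

Total step count: 20. Longest linear sequence: 11 steps (steps 1 to 10, then step 20). The ε branch (steps 11 to 15) and the central branch (steps 16 to 18) join in step 19.

Step 7 (key step). Oxygen transfer may be slow, because conjugation with the dienone lowers the nucleophilicity of C5=C6 and delivery needs the less populated half-chair in which the axial C3 oxygen meets a C1 methyl. Undirected epoxidation or oxidation of the carbinol could then compete and erode facial selectivity. The fallback moves the epoxidation to an allylic alcohol under reagent control; it sets out from 6 and returns at 10. Carbonylation of 6 (Pd(OAc)2, 1,3-bis(diphenylphosphino)propane, CO, MeOH, Et3N) would give methyl (4S)-4-(tert-butyldimethylsilyloxy)-2,6,6-trimethylcyclohex-1-ene-1-carboxylate F1, and i-Bu2AlH would reduce it to [(4S)-4-(tert-butyldimethylsilyloxy)-2,6,6-trimethylcyclohex-1-en-1-yl]methanol F2. Sharpless epoxidation with Ti(OiPr)4, D-(−)-diethyl tartrate and t-BuOOH should place oxygen, under control of the tartrate, on the face that gives the 5R,6S oxirane (the face of the silyloxy group), giving [(1R,2R,4R)-4-(tert-butyldimethylsilyloxy)-2,6,6-trimethyl-7-oxabicyclo[4.1.0]heptan-1-yl]methanol F3. Dess–Martin oxidation would give (1S,2R,4R)-4-(tert-butyldimethylsilyloxy)-2,6,6-trimethyl-7-oxabicyclo[4.1.0]heptane-1-carbaldehyde F4, Wittig reaction with Ph3P=CHC(O)CH3 would give (E)-4-[(1S,2R,4R)-4-(tert-butyldimethylsilyloxy)-2,6,6-trimethyl-7-oxabicyclo[4.1.0]heptan-1-yl]but-3-en-2-one F5, and Bu4NF would then give 10.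

Step 19. The product phosphonate is at least as acidic as 27, so proton exchange followed by a second olefination could give a symmetric double adduct and waste 23. The amide base could also cause vinylogous loss of the C3' carboxylate through C6'. The fallback breaks the symmetry of the central unit before coupling; it sets out from 25 and returns at 29. Monosilylation of 25 (TBSCl, imidazole, one equivalent) would give (2E,4E,6E)-8-(tert-butyldimethylsilyloxy)-2,7-dimethylocta-2,4,6-trien-1-ol F6, PBr3 would give [(2E,4E,6E)-8-bromo-2,7-dimethylocta-2,4,6-trien-1-yl]oxy(tert-butyl)dimethylsilane F7, and P(OEt)3 would give diethyl [(2E,4E,6E)-8-(tert-butyldimethylsilyloxy)-2,7-dimethylocta-2,4,6-trien-1-yl]phosphonate F8. Olefination of 23 with the sodium carbanion of F8 would give (1R,4R)-4-[(1E,3E,5E,7E,9E,11E)-13-(tert-butyldimethylsilyloxy)-3,7,12-trimethyltrideca-1,3,5,7,9,11-hexaen-1-yl]-3,5,5-trimethylcyclohex-2-en-1-yl hexadecanoate F9. Buffered fluoride (Bu4NF, AcOH) would give (1R,4R)-4-[(1E,3E,5E,7E,9E,11E)-13-hydroxy-3,7,12-trimethyltrideca-1,3,5,7,9,11-hexaen-1-yl]-3,5,5-trimethylcyclohex-2-en-1-yl hexadecanoate F10. PBr3 at low temperature would give (1R,4R)-4-[(1E,3E,5E,7E,9E,11E)-13-bromo-3,7,12-trimethyltrideca-1,3,5,7,9,11-hexaen-1-yl]-3,5,5-trimethylcyclohex-2-en-1-yl hexadecanoate F11, and P(OEt)3 would then give 29.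

Step 5. Oxidative addition and insertion at the tetrasubstituted triflate may be slow, so that hydrolysis or reduction of the triflate and polymerisation of the vinyl ketone take over. The fallback builds the side chain through an alkyne; it sets out from 6 and returns at 8. Sonogashira coupling of 6 with but-3-yn-2-ol (Pd(PPh3)4, CuI, i-Pr2NH) would give 4-[(4S)-4-(tert-butyldimethylsilyloxy)-2,6,6-trimethylcyclohex-1-en-1-yl]but-3-yn-2-ol F12. Trans-hydroalumination of the propargylic alcohol with NaAlH2(OCH2CH2OMe)2 would give (E)-4-[(4S)-4-(tert-butyldimethylsilyloxy)-2,6,6-trimethylcyclohex-1-en-1-yl]but-3-en-2-ol F13, and MnO2 would oxidise the allylic alcohol to 8.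

Step 13. Facial selectivity may be poor or reversed if the pseudoaxial side chain shields its face more than the axial methyl shields the other, so that hydride delivery gives the cis alcohol. The fallback makes the cis alcohol on purpose and inverts it with the carboxylate, as on the oxirane end; it sets out from 20 and returns at 23. Reduction of 20 with NaBH4 and CeCl3 in MeOH (axial attack by a small hydride) should favour (2E,4E)-5-[(1R,4S)-4-hydroxy-2,6,6-trimethylcyclohex-2-en-1-yl]-N-methoxy-N,3-dimethylpenta-2,4-dienamide F14. i-Bu2AlH would give (2E,4E)-5-[(1R,4S)-4-hydroxy-2,6,6-trimethylcyclohex-2-en-1-yl]-3-methylpenta-2,4-dienal F15, and Mitsunobu esterification with 15 (PPh3, DIAD) would invert C3' and give 23.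

Step 10. The activated oxyphosphonium ion may eliminate to a ring alkene, or substitution may stall because the long-chain acid is a weak and poorly soluble pronucleophile, leaving material with the hydroxyl configuration unchanged. The fallback separates activation from displacement; it sets out from 14 and returns at 16. MsCl and Et3N would give (2E,4E)-5-[(1S,2R,4R)-4-(methanesulfonyloxy)-2,6,6-trimethyl-7-oxabicyclo[4.1.0]heptan-1-yl]-3-methylpenta-2,4-dienal F16, and SN2 displacement with CsO2C(CH2)14CH3 and 18-crown-6 in toluene at 80 °C would give 16.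

## Further compounds

F1 | step 7 | methyl (4S)-4-(tert-butyldimethylsilyloxy)-2,6,6-trimethylcyclohex-1-ene-1-carboxylate | CC(C)(C)[Si](C)(C)O[C@@H]1CC(C)(C)C(C(=O)OC)=C(C)C1
F2 | step 7 | [(4S)-4-(tert-butyldimethylsilyloxy)-2,6,6-trimethylcyclohex-1-en-1-yl]methanol | CC(C)(C)[Si](C)(C)O[C@@H]1CC(C)(C)C(CO)=C(C)C1
F3 | step 7 | [(1R,2R,4R)-4-(tert-butyldimethylsilyloxy)-2,6,6-trimethyl-7-oxabicyclo[4.1.0]heptan-1-yl]methanol | CC(C)(C)[Si](C)(C)O[C@@H]1CC(C)(C)[C@]2(CO)O[C@]2(C)C1
F4 | step 7 | (1S,2R,4R)-4-(tert-butyldimethylsilyloxy)-2,6,6-trimethyl-7-oxabicyclo[4.1.0]heptane-1-carbaldehyde | CC(C)(C)[Si](C)(C)O[C@@H]1CC(C)(C)[C@]2(C=O)O[C@]2(C)C1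
F5 | step 7 | (E)-4-[(1S,2R,4R)-4-(tert-butyldimethylsilyloxy)-2,6,6-trimethyl-7-oxabicyclo[4.1.0]heptan-1-yl]but-3-en-2-one | CC(C)(C)[Si](C)(C)O[C@@H]1CC(C)(C)[C@]2(/C=C/C(C)=O)O[C@]2(C)C1
F6 | step 19 | (2E,4E,6E)-8-(tert-butyldimethylsilyloxy)-2,7-dimethylocta-2,4,6-trien-1-ol | OC/C(C)=C/C=C/C=C(C)/CO[Si](C)(C)C(C)(C)C
F7 | step 19 | [(2E,4E,6E)-8-bromo-2,7-dimethylocta-2,4,6-trien-1-yl]oxy(tert-butyl)dimethylsilane | BrC/C(C)=C/C=C/C=C(C)/CO[Si](C)(C)C(C)(C)C
F8 | step 19 | diethyl [(2E,4E,6E)-8-(tert-butyldimethylsilyloxy)-2,7-dimethylocta-2,4,6-trien-1-yl]phosphonate | CCOP(=O)(OCC)C/C(C)=C/C=C/C=C(C)/CO[Si](C)(C)C(C)(C)C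
F9 | step 19 | (1R,4R)-4-[(1E,3E,5E,7E,9E,11E)-13-(tert-butyldimethylsilyloxy)-3,7,12-trimethyltrideca-1,3,5,7,9,11-hexaen-1-yl]-3,5,5-trimethylcyclohex-2-en-1-yl hexadecanoate | CC(C)(C)[Si](C)(C)OC/C(C)=C/C=C/C=C(C)/C=C/C=C(C)/C=C/[C@H]1C(C)=C[C@H](OC(=O)CCCCCCCCCCCCCCC)CC1(C)C
F10 | step 19 | (1R,4R)-4-[(1E,3E,5E,7E,9E,11E)-13-hydroxy-3,7,12-trimethyltrideca-1,3,5,7,9,11-hexaen-1-yl]-3,5,5-trimethylcyclohex-2-en-1-yl hexadecanoate | OC/C(C)=C/C=C/C=C(C)/C=C/C=C(C)/C=C/[C@H]1C(C)=C[C@H](OC(=O)CCCCCCCCCCCCCCC)CC1(C)C
F11 | step 19 | (1R,4R)-4-[(1E,3E,5E,7E,9E,11E)-13-bromo-3,7,12-trimethyltrideca-1,3,5,7,9,11-hexaen-1-yl]-3,5,5-trimethylcyclohex-2-en-1-yl hexadecanoate | BrC/C(C)=C/C=C/C=C(C)/C=C/C=C(C)/C=C/[C@H]1C(C)=C[C@H](OC(=O)CCCCCCCCCCCCCCC)CC1(C)C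
F12 | step 5 | 4-[(4S)-4-(tert-butyldimethylsilyloxy)-2,6,6-trimethylcyclohex-1-en-1-yl]but-3-yn-2-ol (both carbinol epimers) | CC(C)(C)[Si](C)(C)O[C@@H]1CC(C)(C)C(C#CC(C)O)=C(C)C1
F13 | step 5 | (E)-4-[(4S)-4-(tert-butyldimethylsilyloxy)-2,6,6-trimethylcyclohex-1-en-1-yl]but-3-en-2-ol (both carbinol epimers) | CC(C)(C)[Si](C)(C)O[C@@H]1CC(C)(C)C(/C=C/C(C)O)=C(C)C1
F14 | step 13 | (2E,4E)-5-[(1R,4S)-4-hydroxy-2,6,6-trimethylcyclohex-2-en-1-yl]-N-methoxy-N,3-dimethylpenta-2,4-dienamide | CON(C)C(=O)/C=C(C)/C=C/[C@H]1C(C)=C[C@@H](O)CC1(C)C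
F15 | step 13 | (2E,4E)-5-[(1R,4S)-4-hydroxy-2,6,6-trimethylcyclohex-2-en-1-yl]-3-methylpenta-2,4-dienal | O=C/C=C(C)/C=C/[C@H]1C(C)=C[C@@H](O)CC1(C)C
F16 | step 10 | (2E,4E)-5-[(1S,2R,4R)-4-(methanesulfonyloxy)-2,6,6-trimethyl-7-oxabicyclo[4.1.0]heptan-1-yl]-3-methylpenta-2,4-dienal | CS(=O)(=O)O[C@@H]1CC(C)(C)[C@]2(/C=C/C(C)=C/C=O)O[C@]2(C)C1
A1 | alternative 1 | [(1R,4R)-4-(tert-butyldimethylsilyloxy)-2,2-dimethyl-6-methylidenecyclohexyl]methyl pivalate (trans) | CC(C)(C)C(=O)OC[C@H]1C(=C)C[C@H](O[Si](C)(C)C(C)(C)C)CC1(C)C
A2 | alternative 1 | (2Z,5S)-5-(tert-butyldimethylsilyloxy)-7-hydroxy-7-methyl-3-[(trimethylsilyl)methyl]oct-2-en-1-yl pivalate | CC(C)(O)C[C@@H](O[Si](C)(C)C(C)(C)C)C/C(C[Si](C)(C)C)=C/COC(=O)C(C)(C)C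
A3 | alternative 2 | tert-butyl{[(1R,4R)-4-[(1E,3E,5E,7E,9E)-10-bromo-3,7-dimethyldeca-1,3,5,7,9-pentaen-1-yl]-3,5,5-trimethylcyclohex-2-en-1-yl]oxy}dimethylsilane (ε-end all-E pentaenyl bromide, bromine at C15) | Br/C=C/C=C(C)/C=C/C=C(C)/C=C/[C@H]1C(C)=C[C@H](O[Si](C)(C)C(C)(C)C)CC1(C)C
A4 | alternative 2 | tert-butyl{[(1R,4R)-4-[(1E,3E,5E)-3-methylocta-1,3,5-trien-7-yn-1-yl]-3,5,5-trimethylcyclohex-2-en-1-yl]oxy}dimethylsilane (ε-end trienyne with terminal C13'≡C14' alkyne) | C#C/C=C/C=C(C)/C=C/[C@H]1C(C)=C[C@H](O[Si](C)(C)C(C)(C)C)CC1(C)C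
A5 | alternative 2 | (E)-1-bromo-2-iodoethene | Br/C=C/I
A6 | alternative 3 | methyl 4-(tert-butyldimethylsilyloxy)-2,2,6-trimethyl-7-oxabicyclo[4.1.0]heptane-1-carboxylate, oxirane anti to the silyloxy group | CC(C)(C)[Si](C)(C)O[C@H]1CC(C)(C)[C@]2(C(=O)OC)O[C@]2(C)C1
A7 | alternative 3 | methyl (5S)-2-chloro-5-(tert-butyldimethylsilyloxy)-3,3-dimethyl-7-oxooctanoate (both C2 epimers) | COC(=O)C(Cl)C(C)(C)C[C@H](O[Si](C)(C)C(C)(C)C)CC(C)=O
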